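**Retrosynthetic overview**

1. The target, (3'S)-3'-hydroxy-4',5'-didehydro-4,5'-retro-β,β-caroten-3-one, is cut at the two disubstituted double bonds C10=C11 and C10'=C11' (two Wittig reactions) into a ring A C14 phosphonium salt, a symmetrical C12 tetraenedial (glyoxal plus two C5 phosphonate units) and a ring B C14 phosphonium salt.
2. Ring B is not made: it is the carbocycle of ketoisophorone. Its C4 carbonyl is reduced enantioselectively (C3', S); its C1 carbonyl receives C7'–C10' by acetylide addition, reduction and a cationic 1,5-transposition to the phosphonium salt.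
3. Ring A is the only ring closed in the route and is closed after ring B is in hand. An acyclic allenyl ketone, joined from mesityl oxide, but-3-yn-2-one and a C4 alkenyl iodide, is enolised and undergoes a 6π-electrocyclisation that forms the C1–C6 bond.
4. Enabling feature: ring A is a 4-alkylidenecyclohex-2-enone whose exocyclic C6=C7 bond sits between the gem-dimethyl carbon C1 and the enone carbon C5. It is therefore the hydrolysed form of a hexatriene C1=C2–C3(O)=C4–C5=C6 whose terminus C6 is the centre of an allene C5=C6=C7; closing C1–C6 leaves the orthogonal C6=C7 π bond as the exocyclic alkene.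
5. Order of rings: ring B (bought closed, decorated in steps 1–5), then ring A (step 12); the mobile alkene geometries are converged to all-E in the last step.

Key step: step 12

Remark: positions are cited by carotenoid numbering (C1–C15 for the keto half, primed numbers for the hydroxy half); the ring-junction double bonds C6=C7 and C6'=C7' and the Wittig-derived double bonds are configurationally mobile in retro-carotenoids, so intermediates are drawn as the isomer expected to predominate and the geometry is converged to the all-E target in step 16.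

**Route**

Step 1
Reactants: 1 ketoisophorone (2,6,6-trimethylcyclohex-2-ene-1,4-dione)
Product: 2 (4S)-4-hydroxy-2,6,6-trimethylcyclohex-2-en-1-one
Conditions: RuCl[(S,S)-TsDPEN](p-cymene) (cat.), KOH (cat.), i-PrOH, rt
Reagents that add atoms: none
Why: Asymmetric transfer hydrogenation should reduce only the less hindered C4 carbonyl (the C1 carbonyl is flanked by the quaternary carbon and the methyl-bearing alkene carbon), and the (S,S) catalyst, with the enone C=C in the role usually played by an aryl group, should give the 4S alcohol that becomes C3' (the mirror-image catalyst would be taken if the sense proved opposite).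

Step 2
Reactants: 2 (4S)-4-hydroxy-2,6,6-trimethylcyclohex-2-en-1-one
Product: 3 (4S)-4-{[tert-butyl(dimethyl)silyl]oxy}-2,6,6-trimethylcyclohex-2-en-1-one
Conditions: TBSCl, imidazole, DMF, rt
Reagents that add atoms: tert-butyldimethylsilyl chloride (CC(C)(C)[Si](C)(C)Cl)
Why: Standard silylation of a secondary allylic alcohol, which masks the C3' hydroxyl against the organolithium, hydride and ylide steps and does not touch the stereocentre.

Step 3
Reactants: 3 (4S)-4-{[tert-butyl(dimethyl)silyl]oxy}-2,6,6-trimethylcyclohex-2-en-1-one; 4 2-methylbut-1-en-3-yne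
Product: 6 (4S)-4-{[tert-butyl(dimethyl)silyl]oxy}-2,6,6-trimethyl-1-(3-methylbut-3-en-1-yn-1-yl)cyclohex-2-en-1-ol (both C1 epimers), via lithium acetylide 5 (not isolated)
Conditions: n-BuLi, THF, −78 °C; then 3, −78 → 0 °C; H2O
Reagents that add atoms: none
Why: 1,2-Addition of a lithium acetylide to the hindered ketone, which has no α-hydrogen to lose; the new carbinol centre is formed without control and is deleted in step 5.

Step 4
Reactants: 6 tertiary propargylic alcohol
Product: 7 (4S)-4-{[tert-butyl(dimethyl)silyl]oxy}-2,6,6-trimethyl-1-[(1E)-3-methylbuta-1,3-dien-1-yl]cyclohex-2-en-1-ol (both C1 epimers)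
Conditions: LiAlH4, THF, 0 → 40 °C; aqueous work-up
Reagents that add atoms: none
Why: The aluminium alkoxide directs trans-hydroalumination of the propargylic triple bond (LiAlH4 reduction of propargylic alcohols), giving the E alkene after hydrolysis while the 1,1-disubstituted alkene and the silyl ether are left alone.

Step 5
Reactants: 7 tertiary dienyl carbinol
Product: 8 {(2E,4E)-4-[(4S)-4-{[tert-butyl(dimethyl)silyl]oxy}-2,6,6-trimethylcyclohex-2-en-1-ylidene]-3-methylbut-2-en-1-yl}triphenylphosphonium bromide
Conditions: PPh3·HBr, CH2Cl2, 0 °C → rt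
Reagents that add atoms: triphenylphosphine hydrobromide ([Br-].[PH+](c1ccccc1)(c1ccccc1)c1ccccc1)
Why: Protonation ionises the tertiary doubly allylic alcohol to a delocalised cation that triphenylphosphine captures at the unhindered terminal CH2 (C10'), the vinylogous form of the allylic-transposition route from tertiary vinyl carbinols to primary allylic phosphonium salts; this creates the conjugated C6'=C7' and C8'=C9' bonds, and the aprotic solvent should spare the silyl ether.

Step 6
Reactants: 9 glyoxal; 10 ethyl (2E)-4-(diethoxyphosphoryl)-3-methylbut-2-enoate (2 equiv)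
Product: 13 diethyl (2E,4E,6E,8E)-3,8-dimethyldeca-2,4,6,8-tetraenedioate, via phosphonate carbanion sodium salt 11 (not isolated), via aldehyde ester 12 (not isolated)
Conditions: NaOEt, EtOH, 0 °C; glyoxal (40% in H2O) added slowly; 0 °C → rt
Reagents that add atoms: none
Why: Two-fold Horner–Wadsworth–Emmons olefination in which the vinylogous phosphonate carbanion reacts at its phosphorus-bearing carbon with each aldehyde group to give E double bonds, the E trisubstituted alkene being carried in from 10.

Step 7
Reactants: 13 tetraene diester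
Product: 14 (2E,4E,6E,8E)-3,8-dimethyldeca-2,4,6,8-tetraene-1,10-diol
Conditions: i-Bu2AlH, CH2Cl2, −78 → 0 °C; Rochelle salt work-up
Reagents that add atoms: none
Why: i-Bu2AlH reduces the conjugated esters in 1,2-fashion to the allylic alcohols without touching the tetraene.

Step 8
Reactants: 14 tetraene diol
Product: 15 (2E,4E,6E,8E)-3,8-dimethyldeca-2,4,6,8-tetraenedial
Conditions: MnO2, CH2Cl2, rt, dark
Reagents that add atoms: none
Why: MnO2 oxidises allylic alcohols selectively to enals without over-oxidation.

Step 9
Reactants: 16 mesityl oxide (4-methylpent-3-en-2-one); 17 but-3-yn-2-one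
Product: 20 methyl 3,7-dimethyl-5-oxooct-6-en-1-yn-3-yl carbonate (racemic), via lithium enolate 18 (not isolated), via lithium aldolate 19 (not isolated)
Conditions: LiN(i-Pr)2, THF, −78 °C; then 17, −78 °C; then ClCO2Me, −78 → −30 °C
Reagents that add atoms: methyl chloroformate (COC(=O)Cl)
Why: Kinetic deprotonation of mesityl oxide at the acetyl methyl group gives the cross-conjugated enolate, which adds 1,2 to the ynone (aldol addition), and the tertiary aldolate is acylated cold before retro-aldol cleavage; the uncontrolled stereocentre is erased in steps 11 and 12.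

Step 10
Reactants: 21 (2E)-3-iodo-2-methylprop-2-en-1-ol
Product: 22 tert-butyl{[(2E)-3-iodo-2-methylprop-2-en-1-yl]oxy}dimethylsilane
Conditions: TBSCl, imidazole, CH2Cl2, 0 °C → rt
Reagents that add atoms: tert-butyldimethylsilyl chloride (CC(C)(C)[Si](C)(C)Cl)
Why: Standard silylation of a primary allylic alcohol so that the iodide can be metalated.

Step 11
Reactants: 22 silyl-protected (E)-alkenyl iodide; 20 propargylic carbonate
Product: 25 (9E)-11-{[tert-butyl(dimethyl)silyl]oxy}-2,6,10-trimethylundeca-2,6,7,9-tetraen-4-one (racemic allene), via alkenyllithium 23 (not isolated), via alkenylzinc bromide 24 (not isolated)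
Conditions: t-BuLi (2 equiv), Et2O, −78 °C; ZnBr2, THF, −78 → 0 °C; then 20, Pd(PPh3)4 (5 mol%), THF, 0 °C → rt
Reagents that add atoms: none
Why: Iodine–lithium exchange and transmetalation keep the E geometry, and Negishi-type coupling of the alkenylzinc with the tertiary propargylic carbonate takes the anti-SN2' course (decarboxylative oxidative addition to an allenylpalladium species, transmetalation, reductive elimination at the alkyne terminus) to give the vinylallene as a racemate under non-basic conditions that spare the β-oxygenated ketone.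

Step 12
Reactants: 25 acyclic allenyl ketone
Product: 28 (4Z)-4-[(2E)-4-{[tert-butyl(dimethyl)silyl]oxy}-3-methylbut-2-en-1-ylidene]-3,5,5-trimethylcyclohex-2-en-1-one, via E enol borinate 26 (not isolated), via cyclic dienol borinate 27 (not isolated)
Conditions: (c-C6H11)2BCl, Et3N, Et2O, −78 → 0 °C; then 25–35 °C, dark, N2; MeOH, pH 7 buffer
Reagents that add atoms: none
Why: (c-C6H11)2BCl with Et3N is the reagent pair that enolises methylene ketones to E enol borinates, so the only sp3 α-position of 25 (C4) is converted into borinate 26 in which C2 and C5 are cis across the new C3=C4 bond, i.e. a (Z)-hexatriene C1=C2–C3=C4–C5=C6 whose last carbon is the allene centre. On warming, 26 should undergo a thermal disrotatory 6π-electrocyclisation of the type known for (Z)-dienyl-allenes (which give 5-alkylidenecyclohexa-1,3-dienes) and for 2-siloxy-hexatrienes: the gem-dimethyl terminus C1 bonds to the allene centre C6 and closes ring A in the six-electron disrotatory mode, while the orthogonal C6=C7 π bond is untouched and becomes the exocyclic double bond. Hydrolysis of the cyclic dienol borinate 27 protonates C2 and frees the C3 ketone in conjugation with C4=C5, so one operation supplies the C1–C6 bond next to the quaternary carbon, the enone and the retro (exocyclic) alkene of ring A from an acyclic chain. No stereocentre is formed (C1 carries two methyl groups) and the stereogenic allene axis of racemic 25 is destroyed, so both enantiomers converge on the same ring; closure anti to the larger C7 substituent should give mainly the Z ring-junction geometry, which is not needed because this bond is reset in steps 15 and 16. The step needs E enolisation (secured by the boron chloride/amine pair and by C4 being the only enolisable carbon) and periselectivity over a [1,5]-hydrogen shift from the C9 methyl group into the allene (favoured by the cumulated terminus, which offers an unhindered p orbital to C1, and by working at or just above room temperature).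

Step 13
Reactants: 28 ring A dienone silyl ether
Product: 30 [(2E,4Z)-3-methyl-4-(2,6,6-trimethyl-4-oxocyclohex-2-en-1-ylidene)but-2-en-1-yl]triphenylphosphonium bromide, via allylic alcohol 29 (not isolated)
Conditions: PPh3·HBr, MeOH, 0 °C → rt
Reagents that add atoms: triphenylphosphine hydrobromide ([Br-].[PH+](c1ccccc1)(c1ccccc1)c1ccccc1)
Why: HBr in methanol first solvolyses the primary allylic silyl ether and then, with triphenylphosphine, converts the allylic alcohol into the primary phosphonium salt (the usual preparation of polyenyl Wittig salts), the electron-poor dienone resisting ionisation elsewhere.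

Step 14
Reactants: 8 ring B phosphonium bromide; 15 C12 tetraenedial (3 equiv, excess recovered)
Product: 32 (all-E)-14-[(4S)-4-{[tert-butyl(dimethyl)silyl]oxy}-2,6,6-trimethylcyclohex-2-en-1-ylidene]-3,8,12-trimethyltetradeca-2,4,6,8,10,12-hexaenal, via ylide 31 (not isolated)
Conditions: 1,2-epoxybutane, EtOH, reflux, dark, N2
Reagents that add atoms: none
Why: Bromide opens the epoxide to an alkoxide that deprotonates the salt, and the semi-stabilised ylide undergoes a Wittig reaction with one aldehyde group of the dialdehyde used in excess, giving mainly the E C10'=C11' bond (any Z isomer is converged in step 16).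

Step 15
Reactants: 30 ring A phosphonium bromide; 32 C26 aldehyde
Product: 34 (3'S)-3'-{[tert-butyl(dimethyl)silyl]oxy}-4',5'-didehydro-4,5'-retro-β,β-caroten-3-one (drawn all-E), via ylide 33 (not isolated)
Conditions: 1,2-epoxybutane, EtOH–CH2Cl2, reflux, dark, N2
Reagents that add atoms: none
Why: The keto-stabilised vinylogous ylide 33 undergoes a Wittig reaction at its phosphorus-bearing carbon to give the E C10=C11 bond without touching the ring ketone; because C6–C7 and C8–C9 have single-bond character in this vinylogous enolate, the ring-junction geometry is reset here and 34 is carried as the all-E isomer together with Z isomers that are converged in step 16.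

Step 16
Reactants: 34 silyl ether of the target
Product: 35 (3'S,all-E)-3'-hydroxy-4',5'-didehydro-4,5'-retro-β,β-caroten-3-one (eschscholtzxanthone)
Conditions: Bu4NF, AcOH, THF, 0 °C → rt; then I2 (cat.), heptane–CH2Cl2, diffuse daylight, N2, rt; crystallisation
Reagents that add atoms: none
Why: Buffered fluoride cleaves the allylic silyl ether without ionising the C3'–O bond, and iodine-catalysed stereomutation, the standard equilibration of carotenoids, should funnel the isomers at C6=C7, C6'=C7', C10=C11 and C10'=C11' to the all-E isomer, the polyene that can stay planar, which crystallisation removes from the equilibrium.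

**Compound list**

1 | ketoisophorone (2,6,6-trimethylcyclohex-2-ene-1,4-dione) | CC1=CC(=O)CC(C)(C)C1=O | starting material
2 | (4S)-4-hydroxy-2,6,6-trimethylcyclohex-2-en-1-one | CC1=C[C@@H](O)CC(C)(C)C1=O | intermediate
3 | (4S)-4-{[tert-butyl(dimethyl)silyl]oxy}-2,6,6-trimethylcyclohex-2-en-1-one | CC1=C[C@@H](O[Si](C)(C)C(C)(C)C)CC(C)(C)C1=O | intermediate
4 | 2-methylbut-1-en-3-yne | C=C(C)C#C | starting material
5 | lithium 3-methylbut-3-en-1-yn-1-ide | [Li]C#CC(C)=C | intermediate
6 | (4S)-4-{[tert-butyl(dimethyl)silyl]oxy}-2,6,6-trimethyl-1-(3-methylbut-3-en-1-yn-1-yl)cyclohex-2-en-1-ol (both C1 epimers) | CC1=C[C@@H](O[Si](C)(C)C(C)(C)C)CC(C)(C)C1(O)C#CC(C)=C | intermediate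
7 | (4S)-4-{[tert-butyl(dimethyl)silyl]oxy}-2,6,6-trimethyl-1-[(1E)-3-methylbuta-1,3-dien-1-yl]cyclohex-2-en-1-ol (both C1 epimers) | CC1=C[C@@H](O[Si](C)(C)C(C)(C)C)CC(C)(C)C1(O)/C=C/C(C)=C | intermediate
8 | {(2E,4E)-4-[(4S)-4-{[tert-butyl(dimethyl)silyl]oxy}-2,6,6-trimethylcyclohex-2-en-1-ylidene]-3-methylbut-2-en-1-yl}triphenylphosphonium bromide | CC1=C[C@@H](O[Si](C)(C)C(C)(C)C)CC(C)(C)/C1=C\C=C(/C)C[P+](c1ccccc1)(c1ccccc1)c1ccccc1.[Br-] | intermediate
9 | glyoxal | O=CC=O | starting material
10 | ethyl (2E)-4-(diethoxyphosphoryl)-3-methylbut-2-enoate | CCOC(=O)/C=C(\C)CP(=O)(OCC)OCC | starting material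
11 | sodium salt of the carbanion of 10 | CCOC(=O)C=C(C)[CH-]P(=O)(OCC)OCC.[Na+] | intermediate
12 | ethyl (2E,4E)-3-methyl-6-oxohexa-2,4-dienoate | CCOC(=O)/C=C(C)/C=C/C=O | intermediate
13 | diethyl (2E,4E,6E,8E)-3,8-dimethyldeca-2,4,6,8-tetraenedioate | CCOC(=O)/C=C(C)/C=C/C=C/C(C)=C/C(=O)OCC | intermediate
14 | (2E,4E,6E,8E)-3,8-dimethyldeca-2,4,6,8-tetraene-1,10-diol | OC/C=C(C)/C=C/C=C/C(C)=C/CO | intermediate
15 | (2E,4E,6E,8E)-3,8-dimethyldeca-2,4,6,8-tetraenedial | O=C/C=C(C)/C=C/C=C/C(C)=C/C=O | intermediate
16 | mesityl oxide (4-methylpent-3-en-2-one) | CC(=O)C=C(C)C | starting material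
17 | but-3-yn-2-one | CC(=O)C#C | starting material
18 | lithium 4-methylpenta-1,3-dien-2-olate | [Li]OC(=C)C=C(C)C | intermediate
19 | lithium 3,7-dimethyl-5-oxooct-6-en-1-yn-3-olate (racemic) | [Li]OC(C)(C#C)CC(=O)C=C(C)C | intermediate
20 | methyl 3,7-dimethyl-5-oxooct-6-en-1-yn-3-yl carbonate (racemic) | C#CC(C)(OC(=O)OC)CC(=O)C=C(C)C | intermediate
21 | (2E)-3-iodo-2-methylprop-2-en-1-ol | OC/C(C)=C/I | starting material
22 | tert-butyl{[(2E)-3-iodo-2-methylprop-2-en-1-yl]oxy}dimethylsilane | CC(C)(C)[Si](C)(C)OC/C(C)=C/I | intermediate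
23 | [(1E)-3-{[tert-butyl(dimethyl)silyl]oxy}-2-methylprop-1-en-1-yl]lithium | CC(C)(C)[Si](C)(C)OC/C(C)=C/[Li] | intermediate
24 | [(1E)-3-{[tert-butyl(dimethyl)silyl]oxy}-2-methylprop-1-en-1-yl]zinc bromide | CC(C)(C)[Si](C)(C)OC/C(C)=C/[Zn]Br | intermediate
25 | (9E)-11-{[tert-butyl(dimethyl)silyl]oxy}-2,6,10-trimethylundeca-2,6,7,9-tetraen-4-one (racemic allene) | CC(C)=CC(=O)CC(C)=C=C/C=C(\C)CO[Si](C)(C)C(C)(C)C | intermediate
26 | E enol dicyclohexylborinate of 25 (B–O trans to the allene carbon C5; racemic allene) | CC(C)=C/C(OB(C1CCCCC1)C1CCCCC1)=C\C(C)=C=C/C=C(\C)CO[Si](C)(C)C(C)(C)C | intermediate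
27 | dicyclohexylborinate of the cyclised dienol (ring A closed) | CC1=CC(OB(C2CCCCC2)C2CCCCC2)=CC(C)(C)/C1=C/C=C(C)/CO[Si](C)(C)C(C)(C)C | intermediate
28 | (4Z)-4-[(2E)-4-{[tert-butyl(dimethyl)silyl]oxy}-3-methylbut-2-en-1-ylidene]-3,5,5-trimethylcyclohex-2-en-1-one | CC1=CC(=O)CC(C)(C)/C1=C/C=C(C)/CO[Si](C)(C)C(C)(C)C | intermediate
29 | (4Z)-4-[(2E)-4-hydroxy-3-methylbut-2-en-1-ylidene]-3,5,5-trimethylcyclohex-2-en-1-one | CC1=CC(=O)CC(C)(C)/C1=C/C=C(C)/CO | intermediate
30 | [(2E,4Z)-3-methyl-4-(2,6,6-trimethyl-4-oxocyclohex-2-en-1-ylidene)but-2-en-1-yl]triphenylphosphonium bromide | CC1=CC(=O)CC(C)(C)/C1=C/C=C(C)/C[P+](c1ccccc1)(c1ccccc1)c1ccccc1.[Br-] | intermediate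
31 | ylide of 8 | CC1=C[C@@H](O[Si](C)(C)C(C)(C)C)CC(C)(C)/C1=C\C=C(/C)C=P(c1ccccc1)(c1ccccc1)c1ccccc1 | intermediate
32 | (all-E)-14-[(4S)-4-{[tert-butyl(dimethyl)silyl]oxy}-2,6,6-trimethylcyclohex-2-en-1-ylidene]-3,8,12-trimethyltetradeca-2,4,6,8,10,12-hexaenal | O=C/C=C(C)/C=C/C=C/C(C)=C/C=C/C(C)=C/C=C1/C(C)=C[C@@H](O[Si](C)(C)C(C)(C)C)CC1(C)C | intermediate
33 | ylide of 30 | CC1=CC(=O)CC(C)(C)/C1=C/C=C(C)/C=P(c1ccccc1)(c1ccccc1)c1ccccc1 | intermediate
34 | (3'S)-3'-{[tert-butyl(dimethyl)silyl]oxy}-4',5'-didehydro-4,5'-retro-β,β-caroten-3-one (all-E) | CC1=CC(=O)CC(C)(C)\C1=C/C=C(C)/C=C/C=C(C)/C=C/C=C/C(C)=C/C=C/C(C)=C/C=C1/C(C)=C[C@@H](O[Si](C)(C)C(C)(C)C)CC1(C)C | intermediate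
35 | (3'S,all-E)-3'-hydroxy-4',5'-didehydro-4,5'-retro-β,β-caroten-3-one | CC1=CC(=O)CC(C)(C)\C1=C/C=C(C)/C=C/C=C(C)/C=C/C=C/C(C)=C/C=C/C(C)=C/C=C1/C(C)=C[C@@H](O)CC1(C)C | target

**Step count and risks**

Total step count: 16. Longest linear sequence: 8 steps (steps 1–5, then 14–16).

Steps most likely to fail:

1. Step 12. The enolisation may give the unreactive enol geometry, or the allenyl enolate may drift into conjugation or undergo a [1,5]-hydrogen shift before the ring closes. The fallback sets out from 25 and fixes the triene geometry thermodynamically instead of kinetically: condensation with pyrrolidine over 4 Å molecular sieves in toluene gives the pyrrolidine dienamine F1, in which allylic 1,3-strain places nitrogen trans to the allenyl carbon and hence C2 cis to C5. Heating closes it to the cyclic dienamine F2. Hydrolysis with buffered aqueous acetic acid returns to the route at 28.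

2. Step 5. After ionisation of the tertiary carbinol under HBr, proton loss toward C3' (1,4-elimination), cleavage of the allylic silyl ether or capture of the cation at the wrong carbon may compete with capture by the phosphine at C10'. The fallback sets out from 7 and avoids free cations: deprotonation with n-BuLi and trapping with methyl chloroformate gives the tertiary dienyl methyl carbonate F3. Pd(PPh3)4 (cat.) and PPh3 in THF should ionise it under neutral conditions to a pentadienyl–palladium complex that the phosphine attacks at the terminal CH2. The methoxide released by decarboxylation then deprotonates the phosphonium ion, so the route is rejoined at ylide 31, which is used directly in step 14 (palladium-catalysed Wittig-type olefination of allylic carbonates).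

3. Step 11. Base-induced β-elimination of the carbonate from the ketone (E1cB) or protonation of the organozinc may outrun the SN2' coupling. The fallback sets out from 20 and from alkenyllithium 23 (made from 22 as in step 11) and turns the elimination into the route: DBU in CH2Cl2 converts 20 into the cross-conjugated dienynone 2,6-dimethylocta-2,5-dien-7-yn-4-one F4. Two equivalents of 23 and CuI give the lithium dialkenylcuprate F5, which should add in 1,6-fashion to the enyne terminus of F4 to give the lithium allenyl enolate F6. Kinetic protonation at C4 with pivalic acid at −78 °C returns to the route at 25.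

Further compounds
F1 | step 12 | pyrrolidine dienamine of 25 (nitrogen trans to the allene carbon C5; racemic allene) | CC(C)=C/C(N1CCCC1)=C\C(C)=C=C/C=C(\C)CO[Si](C)(C)C(C)(C)C
F2 | step 12 | 1-{(4E)-4-[(2E)-4-{[tert-butyl(dimethyl)silyl]oxy}-3-methylbut-2-en-1-ylidene]-3,5,5-trimethylcyclohexa-1,5-dien-1-yl}pyrrolidine | CC1=CC(N2CCCC2)=CC(C)(C)/C1=C/C=C(C)/CO[Si](C)(C)C(C)(C)C
F3 | step 5 | methyl carbonate of 7 | CC1=C[C@@H](O[Si](C)(C)C(C)(C)C)CC(C)(C)C1(OC(=O)OC)/C=C/C(C)=C
F4 | step 11 | 2,6-dimethylocta-2,5-dien-7-yn-4-one (E/Z mixture at C5=C6) | CC(C)=CC(=O)C=C(C)C#C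
F5 | step 11 | lithium bis[(1E)-3-{[tert-butyl(dimethyl)silyl]oxy}-2-methylprop-1-en-1-yl]cuprate | [Li+].CC(C)(C)[Si](C)(C)OC/C(C)=C/[Cu-]/C=C(\C)CO[Si](C)(C)C(C)(C)C
F6 | step 11 | lithium allenyl enolate of 25 | CC(C)=CC(O[Li])=CC(C)=C=C/C=C(\C)CO[Si](C)(C)C(C)(C)C
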